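**Retrosynthetic overview**

1. Numbering: butenolide O1, C2(=O), C3, C4 (hydroxymethyl C4'), C5; side chain C6, C7=C8 (C8 carries hydroxymethyl C8'), C9 onward to the chain-terminal hydroxymethyl. The strategy rests on the Z-trisubstituted C7=C8 alkene: C7–C8–C8' is propargyl alcohol that has taken up two carbon groups anti (C9 on C8, C6 on C7 cis to C8'), and the C5 oxygen lies two bonds from C7, as in an opened terminal epoxide.
2. Key disconnections: C8–C9 (silyl-protected ω-hydroxy-homofarnesyl Grignard reagent from (2E,6E)-farnesol) and C6–C7 (CH2 of an (R,R)-epoxide acetonide from diethyl D-tartrate), both formed in one three-component carbomagnesiation/epoxide-opening step in which no ring is made.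
3. The butenolide, the only ring, is closed afterwards: O5 is esterified with diethylphosphonoacetic acid (C2, C3), C4 is unmasked and oxidised, the ring O1/C2–C5 is closed by intramolecular Horner–Wadsworth–Emmons olefination (C3=C4), and the three silyl ethers are removed last.

Key step: step 16

Remark: the dioxolane carbon C4 is a spectator stereocentre that is erased by oxidation in step 21; C5 (R in the target) is carried unchanged from D-tartrate.

**Branch A: Grignard reagent from farnesol**

Step 1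
Reactants: 1 (2E,6E)-farnesol
Product: 2 (2E,6E)-farnesyl acetate
Conditions: Ac2O, pyridine, DMAP (cat.), CH2Cl2, 0 °C to rt
Reagents that add atoms: acetic anhydride, CC(=O)OC(C)=O
Why: DMAP-catalysed acylation protects the primary allylic alcohol and electronically deactivates the C2=C3 alkene for the allylic oxidation that follows.

Step 2
Reactants: 2 (2E,6E)-farnesyl acetate
Product: 3 (2E,6E,10E)-12-hydroxy-3,7,11-trimethyldodeca-2,6,10-trien-1-yl acetate
Conditions: SeO2 (cat.), salicylic acid (cat.), t-BuOOH, CH2Cl2, 0 °C to rt, stopped at partial conversion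
Reagents that add atoms: tert-butyl hydroperoxide, CC(C)(C)OO (terminal oxygen source; the oxygen is transferred through SeO2, O=[Se]=O)
Why: SeO2-catalysed allylic oxidation (Riley oxidation; ene reaction then [2,3]-sigmatropic shift) should attack the E-methyl group of the terminal, most electron-rich trisubstituted alkene and deliver the E allylic alcohol, the acetate-deactivated C2=C3 alkene being the least reactive.

Step 3
Reactants: 3 (2E,6E,10E)-12-hydroxy-3,7,11-trimethyldodeca-2,6,10-trien-1-yl acetate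
Product: 4 (2E,6E,10E)-12-(tert-butyldiphenylsilyloxy)-3,7,11-trimethyldodeca-2,6,10-trien-1-yl acetate
Conditions: TBDPSCl, imidazole, DMF, 0 °C to rt
Reagents that add atoms: tert-butyldiphenylsilyl chloride, CC(C)(C)[Si](Cl)(c1ccccc1)c1ccccc1
Why: Imidazole-promoted silylation of the primary alcohol, the TBDPS ether being chosen because it must survive the Grignard chemistry and the acidic acetonide cleavage of step 19.

Step 4
Reactants: 4 (2E,6E,10E)-12-(tert-butyldiphenylsilyloxy)-3,7,11-trimethyldodeca-2,6,10-trien-1-yl acetate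
Product: 5 (2E,6E,10E)-12-(tert-butyldiphenylsilyloxy)-3,7,11-trimethyldodeca-2,6,10-trien-1-ol
Conditions: K2CO3 (cat.), MeOH, rt
Reagents that add atoms: none
Why: Base-catalysed methanolysis (transesterification) removes the acetate without touching the silyl ether.

Step 5
Reactants: 5 (2E,6E,10E)-12-(tert-butyldiphenylsilyloxy)-3,7,11-trimethyldodeca-2,6,10-trien-1-ol
Product: 6 (2E,6E,10E)-12-(tert-butyldiphenylsilyloxy)-3,7,11-trimethyldodeca-2,6,10-trienal
Conditions: TEMPO (cat.), PhI(OAc)2, CH2Cl2, rt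
Reagents that add atoms: none
Why: TEMPO/PhI(OAc)2 oxidation (oxoammonium-mediated) converts the allylic alcohol into the enal under neutral, non-isomerising conditions that leave the alkenes and the silyl ether intact.

Step 6
Reactants: 6 (2E,6E,10E)-12-(tert-butyldiphenylsilyloxy)-3,7,11-trimethyldodeca-2,6,10-trienal
Product: 7 (3E,7E,11E)-13-(tert-butyldiphenylsilyloxy)-4,8,12-trimethyltrideca-1,3,7,11-tetraene
Conditions: Ph3PCH3Br, n-BuLi, THF, 0 °C; then 6, −78 °C to rt
Reagents that add atoms: methyltriphenylphosphonium bromide, C[P+](c1ccccc1)(c1ccccc1)c1ccccc1.[Br-]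
Why: Wittig methylenation of the enal with the non-stabilised ylide adds carbon C9 as a terminal vinyl group without affecting the E geometry of the adjacent alkene.

Step 7
Reactants: 7 (3E,7E,11E)-13-(tert-butyldiphenylsilyloxy)-4,8,12-trimethyltrideca-1,3,7,11-tetraene
Product: 9 (3E,7E,11E)-13-(tert-butyldiphenylsilyloxy)-4,8,12-trimethyltrideca-3,7,11-trien-1-ol, via B-alkyl-9-BBN borane 8 (not isolated)
Conditions: 9-BBN, THF, 0 °C to rt; then NaOH, H2O2, 0 °C
Reagents that add atoms: hydrogen peroxide, OO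
Why: Hydroboration–oxidation with the bulky, regioselective 9-BBN places boron on the terminal CH2 of the only monosubstituted alkene (the trisubstituted alkenes do not react), and oxidation with retention gives the primary homoallylic alcohol.

Step 8
Reactants: 9 (3E,7E,11E)-13-(tert-butyldiphenylsilyloxy)-4,8,12-trimethyltrideca-3,7,11-trien-1-ol
Product: 10 (3E,7E,11E)-1-bromo-13-(tert-butyldiphenylsilyloxy)-4,8,12-trimethyltrideca-3,7,11-triene
Conditions: CBr4, PPh3, CH2Cl2, 0 °C
Reagents that add atoms: carbon tetrabromide, BrC(Br)(Br)Br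
Why: The Appel reaction converts the primary alcohol into the bromide under neutral conditions that preserve the silyl ether and the alkenes.

Step 9
Reactants: 10 (3E,7E,11E)-1-bromo-13-(tert-butyldiphenylsilyloxy)-4,8,12-trimethyltrideca-3,7,11-triene
Product: 11 [(3E,7E,11E)-13-(tert-butyldiphenylsilyloxy)-4,8,12-trimethyltrideca-3,7,11-trien-1-yl]magnesium bromide (titrated THF solution)
Conditions: Mg turnings (I2-activated), THF, rt to 40 °C
Reagents that add atoms: magnesium, [Mg]
Why: Grignard formation by oxidative insertion of magnesium into the primary C–Br bond, the homoallylic reagent being stable at these temperatures and the silyl ether inert.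

**Branch B: (R,R)-epoxide from diethyl D-tartrate**

Step 10
Reactants: 12 diethyl D-tartrate
Product: 13 diethyl (4S,5S)-2-phenyl-1,3-dioxolane-4,5-dicarboxylate
Conditions: PhCH(OMe)2, p-TsOH (cat.), toluene, 80 °C, MeOH distilled off
Reagents that add atoms: benzaldehyde dimethyl acetal, COC(OC)c1ccccc1
Why: Acid-catalysed transacetalisation ties the two secondary hydroxyls into a benzylidene acetal without touching the stereocentres.

Step 11
Reactants: 13 diethyl (4S,5S)-2-phenyl-1,3-dioxolane-4,5-dicarboxylate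
Product: 14 2-O-benzyl-D-threitol, (2R,3R)-3-(benzyloxy)butane-1,2,4-triol
Conditions: LiAlH4, AlCl3, Et2O/CH2Cl2, 0 °C to reflux
Reagents that add atoms: none
Why: The mixed chloroalane reagent reduces both esters and reductively opens the benzylidene acetal to a benzyl ether (hydride attack on the oxocarbenium ion), and because the substrate is C2-symmetric either C–O cleavage gives the same mono-O-benzyl triol with both stereocentres intact.

Step 12
Reactants: 14 2-O-benzyl-D-threitol
Product: 15 (2R)-2-(benzyloxy)-2-[(4R)-2,2-dimethyl-1,3-dioxolan-4-yl]ethan-1-ol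
Conditions: 2,2-dimethoxypropane, p-TsOH (cat.), acetone, rt
Reagents that add atoms: 2,2-dimethoxypropane, COC(C)(C)OC
Why: Thermodynamic acetalisation closes the five-membered dioxolane on the vicinal diol in preference to a six-membered 1,3-dioxane, leaving the primary hydroxyl next to the benzyloxy carbon free.

Step 13
Reactants: 15 (2R)-2-(benzyloxy)-2-[(4R)-2,2-dimethyl-1,3-dioxolan-4-yl]ethan-1-ol
Product: 16 (1R)-1-[(4R)-2,2-dimethyl-1,3-dioxolan-4-yl]ethane-1,2-diol
Conditions: H2 (1 atm), Pd/C, EtOAc, rt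
Reagents that add atoms: none
Why: Catalytic hydrogenolysis cleaves the benzyl ether under neutral conditions that leave the acetonide untouched.

Step 14
Reactants: 16 (1R)-1-[(4R)-2,2-dimethyl-1,3-dioxolan-4-yl]ethane-1,2-diol
Product: 17 (2R)-2-[(4R)-2,2-dimethyl-1,3-dioxolan-4-yl]-2-hydroxyethyl 4-methylbenzenesulfonate
Conditions: TsCl, Et3N, Bu2SnO (cat.), CH2Cl2, 0 °C to rt
Reagents that add atoms: p-toluenesulfonyl chloride, Cc1ccc(cc1)S(Cl)(=O)=O
Why: Stannylene-catalysed selective sulfonylation of the 1,2-diol, in which Bu2SnO activates the diol and the less hindered primary oxygen is tosylated, so that purification of the monotosylate secures the configuration of the later epoxide.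

Step 15
Reactants: 17 (2R)-2-[(4R)-2,2-dimethyl-1,3-dioxolan-4-yl]-2-hydroxyethyl 4-methylbenzenesulfonate
Product: 18 (R)-2-[(4R)-2,2-dimethyl-1,3-dioxolan-4-yl]oxirane
Conditions: K2CO3, MeOH, 0 °C to rt
Reagents that add atoms: none
Why: Intramolecular Williamson etherification (3-exo-tet displacement of the primary tosylate by the neighbouring alkoxide) forms the terminal epoxide with retention at the carbinol carbon, since no bond to it is broken.

**Union and endgame**

Step 16
Reactants: 19 propargyl alcohol; 11 [(3E,7E,11E)-13-(tert-butyldiphenylsilyloxy)-4,8,12-trimethyltrideca-3,7,11-trien-1-yl]magnesium bromide; 18 (R)-2-[(4R)-2,2-dimethyl-1,3-dioxolan-4-yl]oxirane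
Product: 22 (1R,3Z,7E,11E,15E)-1-[(4R)-2,2-dimethyl-1,3-dioxolan-4-yl]-4-(hydroxymethyl)-8,12,16-trimethyl-17-(tert-butyldiphenylsilyloxy)heptadeca-3,7,11,15-tetraen-1-ol, via chloromagnesium propargyl alkoxide 20 (not isolated), via cyclic alkenylmagnesium alkoxide 21 (not isolated)
Conditions: i-PrMgCl (1.0 equiv), THF, −40 °C; CuI (10 mol%), 11 (1.2 equiv), −20 °C to rt; then 18 (1.3 equiv), CuI (5 mol%), −30 °C to rt; aq NH4Cl
Reagents that add atoms: none
Why: Proposed new method: the chloromagnesium alkoxide 20 holds the copper-activated Grignard reagent 11 at the triple bond so that the homofarnesyl group is delivered to the internal alkyne carbon (C8) and magnesium ends on the terminal carbon (C7) anti to it, locked in the five-membered oxamagnesacycle 21, exactly as in the known CuI-catalysed carbomagnesiation of propargyl alcohol that is normally quenched with iodine, carbon dioxide or allyl halides. The closest precedent for the second stage is the CuI-catalysed opening of terminal epoxides by alkenyl Grignard reagents, and the same catalyst should here transmetallate 21 to an alkenylcopper species that attacks the unsubstituted carbon of epoxide 18 in SN2 fashion with retention of the alkene geometry. No ring is closed (the chelate is only a transient template) and no stereocentre is created: C5 keeps its R configuration because only the C6–O bond of the epoxide breaks, and the chelate fixes C6 cis to C8' and trans to C9, that is the Z alkene. The step needs regioselective and anti-selective addition to the alkyne (both secured by the alkoxide chelate), attack at the epoxide CH2 (secured by sterics) and reaction of the alkenyl- in preference to residual alkylmagnesium (addressed by keeping 11 close to stoichiometric, pre-forming the alkoxide with a sacrificial Grignard reagent and using the epoxide in slight excess).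

Step 17
Reactants: 22 diol from step 16
Product: 23 (1R,3Z,7E,11E,15E)-17-(tert-butyldiphenylsilyloxy)-4-[(tert-butyldiphenylsilyloxy)methyl]-1-[(4R)-2,2-dimethyl-1,3-dioxolan-4-yl]-8,12,16-trimethylheptadeca-3,7,11,15-tetraen-1-ol
Conditions: TBDPSCl (1.05 equiv), imidazole, CH2Cl2, −10 to 0 °C
Reagents that add atoms: tert-butyldiphenylsilyl chloride, CC(C)(C)[Si](Cl)(c1ccccc1)c1ccccc1
Why: Selective silylation, the primary allylic C8' hydroxyl reacting much faster with the bulky silyl chloride than the hindered secondary C5 hydroxyl next to the dioxolane.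

Step 18
Reactants: 23 bis-TBDPS ether with free C5 hydroxyl
Product: 24 O5-(diethylphosphonoacetyl) ester of 23 (C5 R, acetonide and both TBDPS ethers retained)
Conditions: (EtO)2P(O)CH2CO2H, DCC, DMAP (cat.), CH2Cl2, 0 °C to rt
Reagents that add atoms: diethylphosphonoacetic acid, CCOP(=O)(CC(=O)O)OCC
Why: Steglich esterification (DCC/DMAP) attaches the phosphonoacetyl unit (C2, C3) to O5 with retention, as no bond to C5 is broken.

Step 19
Reactants: 24 phosphonoacetate acetonide
Product: 25 O5-(diethylphosphonoacetyl) diol with free (4R)-C4 and C4' hydroxyls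
Conditions: AcOH/THF/H2O (3:1:1), 40 °C
Reagents that add atoms: none
Why: Mild aqueous acid hydrolysis of the terminal acetonide, under which TBDPS ethers and the ester should be stable and acyl migration slow.

Step 20
Reactants: 25 phosphonoacetate diol
Product: 26 C4'-O-TBS ether of 25 with free C4 hydroxyl
Conditions: TBSCl, imidazole, CH2Cl2, −20 to 0 °C
Reagents that add atoms: tert-butyldimethylsilyl chloride, CC(C)(C)[Si](C)(C)Cl
Why: Selective silylation of the primary C4' hydroxyl over the secondary C4 hydroxyl, run cold and briefly to suppress acyl migration.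

Step 21
Reactants: 26 C4 carbinol
Product: 27 C4 ketone: (R)-C5 diethylphosphonoacetate flanked by the C4 carbonyl bearing CH2OTBS
Conditions: Dess–Martin periodinane, CH2Cl2, 0 °C to rt
Reagents that add atoms: none
Why: Dess–Martin oxidation converts the C4 carbinol into the ketone under near-neutral conditions that should not epimerise the adjacent C5 centre.

Step 22
Reactants: 27 keto phosphonoacetate
Product: 28 (5R)-butenolide with C4'-OTBS, C8'-OTBDPS and chain-terminal OTBDPS
Conditions: LiCl, i-Pr2NEt, MeCN/THF, 0 °C to rt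
Reagents that add atoms: none
Why: Intramolecular Horner–Wadsworth–Emmons olefination under mild LiCl/amine (Masamune–Roush) conditions, in which the chelated phosphonate anion adds to the C4 ketone and loses diethyl phosphate to form C3=C4 inside a five-membered ring where only the ring geometry is possible, C5 remaining R.

Step 23
Reactants: 28 tris-silyl butenolide
Product: 29 Hippolide F
Conditions: HF·pyridine, pyridine, THF, 0 °C to rt
Reagents that add atoms: none
Why: Fluoride-mediated desilylation under buffered, non-basic conditions removes the TBS and both TBDPS ethers without exposing the base-sensitive C5 centre of the butenolide to basic fluoride.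

**Compound list**

1 | (2E,6E)-farnesol | CC(C)=CCC/C(C)=C/CC/C(C)=C/CO | starting material
2 | (2E,6E)-farnesyl acetate | CC(C)=CCC/C(C)=C/CC/C(C)=C/COC(C)=O | intermediate
3 | (2E,6E,10E)-12-hydroxy-3,7,11-trimethyldodeca-2,6,10-trien-1-yl acetate | C/C(=C\CC/C(C)=C/CC/C(C)=C/COC(C)=O)CO | intermediate
4 | (2E,6E,10E)-12-(tert-butyldiphenylsilyloxy)-3,7,11-trimethyldodeca-2,6,10-trien-1-yl acetate | C/C(=C\CC/C(C)=C/CC/C(C)=C/COC(C)=O)CO[Si](c1ccccc1)(c1ccccc1)C(C)(C)C | intermediate
5 | (2E,6E,10E)-12-(tert-butyldiphenylsilyloxy)-3,7,11-trimethyldodeca-2,6,10-trien-1-ol | C/C(=C\CC/C(C)=C/CC/C(C)=C/CO)CO[Si](c1ccccc1)(c1ccccc1)C(C)(C)C | intermediate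
6 | (2E,6E,10E)-12-(tert-butyldiphenylsilyloxy)-3,7,11-trimethyldodeca-2,6,10-trienal | C/C(=C\CC/C(C)=C/CC/C(C)=C/C=O)CO[Si](c1ccccc1)(c1ccccc1)C(C)(C)C | intermediate
7 | (3E,7E,11E)-13-(tert-butyldiphenylsilyloxy)-4,8,12-trimethyltrideca-1,3,7,11-tetraene | C/C(=C\CC/C(C)=C/CC/C(C)=C/C=C)CO[Si](c1ccccc1)(c1ccccc1)C(C)(C)C | intermediate
8 | 9-[(3E,7E,11E)-13-(tert-butyldiphenylsilyloxy)-4,8,12-trimethyltrideca-3,7,11-trien-1-yl]-9-borabicyclo[3.3.1]nonane | C/C(=C\CC/C(C)=C/CC/C(C)=C/CCB1C2CCCC1CCC2)CO[Si](c1ccccc1)(c1ccccc1)C(C)(C)C | intermediate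
9 | (3E,7E,11E)-13-(tert-butyldiphenylsilyloxy)-4,8,12-trimethyltrideca-3,7,11-trien-1-ol | C/C(=C\CC/C(C)=C/CC/C(C)=C/CCO)CO[Si](c1ccccc1)(c1ccccc1)C(C)(C)C | intermediate
10 | (3E,7E,11E)-1-bromo-13-(tert-butyldiphenylsilyloxy)-4,8,12-trimethyltrideca-3,7,11-triene | C/C(=C\CC/C(C)=C/CC/C(C)=C/CCBr)CO[Si](c1ccccc1)(c1ccccc1)C(C)(C)C | intermediate
11 | [(3E,7E,11E)-13-(tert-butyldiphenylsilyloxy)-4,8,12-trimethyltrideca-3,7,11-trien-1-yl]magnesium bromide | C/C(=C\CC/C(C)=C/CC/C(C)=C/CC[Mg]Br)CO[Si](c1ccccc1)(c1ccccc1)C(C)(C)C | intermediate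
12 | diethyl D-tartrate, diethyl (2S,3S)-2,3-dihydroxybutanedioate | CCOC(=O)[C@@H](O)[C@H](O)C(=O)OCC | starting material
13 | diethyl (4S,5S)-2-phenyl-1,3-dioxolane-4,5-dicarboxylate | CCOC(=O)[C@H]1OC(c2ccccc2)O[C@@H]1C(=O)OCC | intermediate
14 | 2-O-benzyl-D-threitol, (2R,3R)-3-(benzyloxy)butane-1,2,4-triol | OC[C@@H](O)[C@H](OCc1ccccc1)CO | intermediate
15 | (2R)-2-(benzyloxy)-2-[(4R)-2,2-dimethyl-1,3-dioxolan-4-yl]ethan-1-ol | CC1(C)OC[C@@H](O1)[C@H](OCc1ccccc1)CO | intermediate
16 | (1R)-1-[(4R)-2,2-dimethyl-1,3-dioxolan-4-yl]ethane-1,2-diol | CC1(C)OC[C@@H](O1)[C@H](O)CO | intermediate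
17 | (2R)-2-[(4R)-2,2-dimethyl-1,3-dioxolan-4-yl]-2-hydroxyethyl 4-methylbenzenesulfonate | CC1(C)OC[C@@H](O1)[C@H](O)COS(=O)(=O)c1ccc(C)cc1 | intermediate
18 | (R)-2-[(4R)-2,2-dimethyl-1,3-dioxolan-4-yl]oxirane | C1O[C@H]1[C@H]2COC(C)(C)O2 | intermediate
19 | propargyl alcohol | C#CCO | starting material
20 | chloromagnesium prop-2-yn-1-olate | C#CCO[Mg]Cl | intermediate
21 | 4-[(3E,7E,11E)-13-(tert-butyldiphenylsilyloxy)-4,8,12-trimethyltrideca-3,7,11-trien-1-yl]-2,5-dihydro-1,2-oxamagnesole (cyclic alkenylmagnesium alkoxide, Mg on C7 cis to C8') | C/C(=C\CC/C(C)=C/CC/C(C)=C/CCC1=C[Mg]OC1)CO[Si](c1ccccc1)(c1ccccc1)C(C)(C)C | intermediate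
22 | (1R,3Z,7E,11E,15E)-1-[(4R)-2,2-dimethyl-1,3-dioxolan-4-yl]-4-(hydroxymethyl)-8,12,16-trimethyl-17-(tert-butyldiphenylsilyloxy)heptadeca-3,7,11,15-tetraen-1-ol | C/C(=C\CC/C(C)=C/CC/C(C)=C/CC/C(=C/C[C@@H](O)[C@H]1COC(C)(C)O1)CO)CO[Si](c1ccccc1)(c1ccccc1)C(C)(C)C | intermediate
23 | (1R,3Z,7E,11E,15E)-17-(tert-butyldiphenylsilyloxy)-4-[(tert-butyldiphenylsilyloxy)methyl]-1-[(4R)-2,2-dimethyl-1,3-dioxolan-4-yl]-8,12,16-trimethylheptadeca-3,7,11,15-tetraen-1-ol | C/C(=C\CC/C(C)=C/CC/C(C)=C/CC/C(=C/C[C@@H](O)[C@H]1COC(C)(C)O1)CO[Si](c1ccccc1)(c1ccccc1)C(C)(C)C)CO[Si](c1ccccc1)(c1ccccc1)C(C)(C)C | intermediate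
24 | O5-(diethylphosphonoacetyl) ester of 23 (C5 R; (4R)-acetonide; C8' and chain-terminal TBDPS ethers) | C/C(=C\CC/C(C)=C/CC/C(C)=C/CC/C(=C/C[C@@H](OC(=O)CP(=O)(OCC)OCC)[C@H]1COC(C)(C)O1)CO[Si](c1ccccc1)(c1ccccc1)C(C)(C)C)CO[Si](c1ccccc1)(c1ccccc1)C(C)(C)C | intermediate
25 | O5-(diethylphosphonoacetyl) (4R)-C4,C4'-diol (acetonide removed) | C/C(=C\CC/C(C)=C/CC/C(C)=C/CC/C(=C/C[C@@H](OC(=O)CP(=O)(OCC)OCC)[C@H](O)CO)CO[Si](c1ccccc1)(c1ccccc1)C(C)(C)C)CO[Si](c1ccccc1)(c1ccccc1)C(C)(C)C | intermediate
26 | C4'-O-TBS ether of 25 with free (4R)-C4 hydroxyl | C/C(=C\CC/C(C)=C/CC/C(C)=C/CC/C(=C/C[C@@H](OC(=O)CP(=O)(OCC)OCC)[C@H](O)CO[Si](C)(C)C(C)(C)C)CO[Si](c1ccccc1)(c1ccccc1)C(C)(C)C)CO[Si](c1ccccc1)(c1ccccc1)C(C)(C)C | intermediate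
27 | C4 ketone: (R)-C5 diethylphosphonoacetate next to the C4 carbonyl bearing CH2OTBS | C/C(=C\CC/C(C)=C/CC/C(C)=C/CC/C(=C/C[C@@H](OC(=O)CP(=O)(OCC)OCC)C(=O)CO[Si](C)(C)C(C)(C)C)CO[Si](c1ccccc1)(c1ccccc1)C(C)(C)C)CO[Si](c1ccccc1)(c1ccccc1)C(C)(C)C | intermediate
28 | (5R)-butenolide tris-silyl ether: 4-(TBS-oxymethyl)furan-2(5H)-one carrying at C5 the (Z)-C7=C8 side chain with C8'-OTBDPS and chain-terminal OTBDPS | C/C(=C\CC/C(C)=C/CC/C(C)=C/CC/C(=C/C[C@H]1OC(=O)C=C1CO[Si](C)(C)C(C)(C)C)CO[Si](c1ccccc1)(c1ccccc1)C(C)(C)C)CO[Si](c1ccccc1)(c1ccccc1)C(C)(C)C | intermediate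
29 | Hippolide F | C/C(=C\CC/C(C)=C/CC/C(C)=C/CC/C(=C/C[C@H]1OC(=O)C=C1CO)CO)CO | target

**Step count and risks**

Total: 23 steps. Longest linear sequence: 17 steps (steps 1–9 and 16–23); the epoxide branch (steps 10–15) is convergent.

Steps most likely to fail:

1. Step 16 (proposed new method). The chelated alkenylmagnesium 21 may be protonated by unreacted alkyne or react too slowly with the epoxide, so that residual alkylmagnesium or magnesium halide (halohydrin formation) consumes 18 instead. The fallback uses known chemistry and sets out from 19 and 11. The carbomagnesiation is run as in step 16 as far as 21, which is quenched with I2, the established trap, to give the (Z)-iodo alcohol F1. Silylation (TBDPSCl, imidazole) gives the iodo bis-silyl ether F2. Iodine–lithium exchange (t-BuLi, Et2O, −78 °C, kept cold so that the silyl group stays on oxygen) gives the alkenyllithium F3 with retention of geometry. F3 opens 18 at its CH2 carbon in the presence of BF3·OEt2 at −78 °C and gives 23 directly, where the route is rejoined before step 18.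

2. Step 19. During or after acetonide cleavage the phosphonoacetyl group may migrate from O5 to the freed O4 or O4', and the allylic silyl ethers may be partly lost in acid. The fallback sets out from 23 and carries O5 as an ether so that no acyl group sits next to the free diol. O5 is protected as the PMB ether F4 (4-methoxybenzyl trichloroacetimidate, La(OTf)3 cat., toluene). The acetonide is hydrolysed as in step 19 to the diol F5, O4' is silylated (TBSCl, imidazole) to F6, and C4 is oxidised with Dess–Martin periodinane to the ketone F7. The PMB ether is removed with DDQ in buffered CH2Cl2/H2O to give the α-hydroxy ketone F8. Esterification of F8 with diethylphosphonoacetic acid (DCC, 0 °C) gives 27, where the route is rejoined before step 22.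

3. Step 22. Base may deprotonate C5 of 27 (α to the ketone and activated by the acyloxy group) or the γ-position of butenolide 28, eroding the configuration at C5, and olefination of the ketone may be slow. The fallback replaces the phosphonate anion by a neutral phosphorus ylide. It sets out from 23 and runs through PMB ether F4, diol F5, silyl ether F6, ketone F7 and α-hydroxy ketone F8 as described above. F8 is then heated with ketenylidenetriphenylphosphorane (Ph3P=C=C=O) in toluene at 80 °C. O-acylation gives the acyl ylide F9, which closes the ring by intramolecular Wittig reaction without added base and gives 28, where the route is rejoined before step 23.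

**Further compounds**

F1 | step 16 | (Z)-iodo alcohol: (2Z,6E,10E,14E)-2-(iodomethylidene) homofarnesyl carbinol, iodine on C7 cis to the C8' hydroxymethyl, chain-terminal OTBDPS | C/C(=C\CC/C(C)=C/CC/C(C)=C/CC/C(=C/I)CO)CO[Si](c1ccccc1)(c1ccccc1)C(C)(C)C
F2 | step 16 | C8'-O-TBDPS ether of F1 | C/C(=C\CC/C(C)=C/CC/C(C)=C/CC/C(=C/I)CO[Si](c1ccccc1)(c1ccccc1)C(C)(C)C)CO[Si](c1ccccc1)(c1ccccc1)C(C)(C)C
F3 | step 16 | alkenyllithium from F2 (lithium on C7, cis to C8') | C/C(=C\CC/C(C)=C/CC/C(C)=C/CC/C(=C/[Li])CO[Si](c1ccccc1)(c1ccccc1)C(C)(C)C)CO[Si](c1ccccc1)(c1ccccc1)C(C)(C)C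
F4 | step 19 | O5-PMB ether of 23 (C5 R, (4R)-acetonide) | C/C(=C\CC/C(C)=C/CC/C(C)=C/CC/C(=C/C[C@@H](OCc1ccc(OC)cc1)[C@H]1COC(C)(C)O1)CO[Si](c1ccccc1)(c1ccccc1)C(C)(C)C)CO[Si](c1ccccc1)(c1ccccc1)C(C)(C)C
F5 | step 19 | O5-PMB (4R)-C4,C4'-diol | C/C(=C\CC/C(C)=C/CC/C(C)=C/CC/C(=C/C[C@@H](OCc1ccc(OC)cc1)[C@H](O)CO)CO[Si](c1ccccc1)(c1ccccc1)C(C)(C)C)CO[Si](c1ccccc1)(c1ccccc1)C(C)(C)C
F6 | step 19 | C4'-O-TBS ether of F5 | C/C(=C\CC/C(C)=C/CC/C(C)=C/CC/C(=C/C[C@@H](OCc1ccc(OC)cc1)[C@H](O)CO[Si](C)(C)C(C)(C)C)CO[Si](c1ccccc1)(c1ccccc1)C(C)(C)C)CO[Si](c1ccccc1)(c1ccccc1)C(C)(C)C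
F7 | step 19 | C4 ketone with (R)-C5 OPMB | C/C(=C\CC/C(C)=C/CC/C(C)=C/CC/C(=C/C[C@@H](OCc1ccc(OC)cc1)C(=O)CO[Si](C)(C)C(C)(C)C)CO[Si](c1ccccc1)(c1ccccc1)C(C)(C)C)CO[Si](c1ccccc1)(c1ccccc1)C(C)(C)C
F8 | step 19 | (R)-C5 α-hydroxy ketone | C/C(=C\CC/C(C)=C/CC/C(C)=C/CC/C(=C/C[C@@H](O)C(=O)CO[Si](C)(C)C(C)(C)C)CO[Si](c1ccccc1)(c1ccccc1)C(C)(C)C)CO[Si](c1ccccc1)(c1ccccc1)C(C)(C)C
F9 | step 22 | O5-(triphenylphosphoranylidene)acetate of F8 (acyl ylide) | C/C(=C\CC/C(C)=C/CC/C(C)=C/CC/C(=C/C[C@@H](OC(=O)C=P(c1ccccc1)(c1ccccc1)c1ccccc1)C(=O)CO[Si](C)(C)C(C)(C)C)CO[Si](c1ccccc1)(c1ccccc1)C(C)(C)C)CO[Si](c1ccccc1)(c1ccccc1)C(C)(C)C
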